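**Retrosynthetic overview**

- Target 25 comes from 22 by desilylation and ester hydrolysis. The benzene ring is the only ring, arrives with 1, and no ring is formed anywhere.
- 22 is cut at C3'-C4' into (E)-alkenyl iodide 18 and 4-methylpent-3-enal 20. The strategy rests on the single stereocentre C4', a secondary allylic carbinol lying between alkenyl carbon C3' (E-olefin C2'=C3', methyl on C3') and C5'H2 of the prenyl end, in the chain bound through C1' to the benzene ring.
- 18 comes from 2-butynyl arene 16 by syn-hydrozirconation and iodination. 16 comes from benzylic chloride 13 and a propynyl metal; C1' is the formyl carbon of 1.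
- The short chain (C1''-C4'') comes from cross-metathesis of an allyl group with methacrolein, 1,2-reduction and silylation. The allyl group is put on by O-allylation and Claisen rearrangement of 1.

Key step: step 12

Assumption (symmetry): ring carbons 3 and 5 of the 4-methoxybenzoate core are equivalent, so it does not matter which flank carries which chain.
Assumption (sense of induction): the (S)-configured oxazoline-sulfonamide ligand is taken to deliver the 4'R carbinol; this would be checked by MTPA ester analysis of 22 on the first run, and the (R)-ligand used instead if the sense is opposite.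
Remark: the chiral ligand is a known auxiliary made separately, and its preparation is not counted among the steps.

**Route**

Step 1
Reactants: 1 methyl 3-formyl-4-hydroxybenzoate; 2 allyl bromide
Product: 3 methyl 3-formyl-4-(prop-2-enyloxy)benzoate
Conditions: K2CO3, DMF, rt to 50 °C
Reagents that add atoms: none
Why: Williamson ether synthesis, in which the acidic phenol (ortho-formyl, para-ester) is alkylated at oxygen by the allylic bromide and nothing else in 1 is electrophile-sensitive.

Step 2
Reactants: 3 methyl 3-formyl-4-(prop-2-enyloxy)benzoate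
Product: 5 methyl 3-formyl-4-hydroxy-5-(prop-2-enyl)benzoate, via ortho-dienone 4 (not isolated)
Conditions: N,N-diethylaniline, 190 °C, sealed tube
Reagents that add atoms: none
Why: Aromatic Claisen rearrangement, whose [3,3]-shift can deliver the allyl group only to the one free ortho carbon, giving dienone 4 that tautomerises to the phenol.

Step 3
Reactants: 5 methyl 3-formyl-4-hydroxy-5-(prop-2-enyl)benzoate
Product: 6 methyl 3-formyl-4-methoxy-5-(prop-2-enyl)benzoate
Conditions: MeI, K2CO3, DMF, rt
Reagents that add atoms: iodomethane, CI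
Why: Williamson O-methylation of the phenoxide; K2CO3 is too weak to move the allyl double bond into conjugation.

Step 4
Reactants: 6 methyl 3-formyl-4-methoxy-5-(prop-2-enyl)benzoate
Product: 7 methyl 3-(hydroxymethyl)-4-methoxy-5-(prop-2-enyl)benzoate
Conditions: NaBH4, MeOH, 0 °C
Reagents that add atoms: none
Why: Borohydride reduction is chemoselective for the aryl aldehyde over the methyl ester at 0 °C.

Step 5
Reactants: 7 methyl 3-(hydroxymethyl)-4-methoxy-5-(prop-2-enyl)benzoate
Product: 9 methyl 3-(chloromethyl)-4-methoxy-5-(prop-2-enyl)benzoate, via benzylic mesylate 8 (not isolated)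
Conditions: MsCl, Et3N, THF, 0 °C; then LiCl, rt
Reagents that add atoms: methanesulfonyl chloride, CS(=O)(=O)Cl (mesyl group of 8); lithium chloride, [Li+].[Cl-] (chlorine of 9)
Why: Sulfonylation followed by SN2 displacement with chloride at the primary benzylic carbon, under conditions that leave the ester and the allyl group alone.

Step 6
Reactants: 9 methyl 3-(chloromethyl)-4-methoxy-5-(prop-2-enyl)benzoate; 10 methacrolein
Product: 11 methyl 3-(chloromethyl)-4-methoxy-5-[(E)-3-methyl-4-oxobut-2-enyl]benzoate
Conditions: 10 (5 equiv), second-generation Hoveyda-Grubbs catalyst RuCl2(H2IMes)(=CH-C6H4-2-OiPr) (5 mol%), CH2Cl2, 40 °C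
Reagents that add atoms: none
Why: Olefin cross-metathesis of a terminal alkene with methacrolein, which is reversible and should settle on the conjugated E-trisubstituted enal (formyl trans to the benzylic CH2) with loss of ethene; the benzylic chloride is inert to the ruthenium carbene.

Step 7
Reactants: 11 methyl 3-(chloromethyl)-4-methoxy-5-[(E)-3-methyl-4-oxobut-2-enyl]benzoate
Product: 12 methyl 3-(chloromethyl)-5-[(E)-4-hydroxy-3-methylbut-2-enyl]-4-methoxybenzoate
Conditions: NaBH4, CeCl3·7H2O, MeOH, -20 °C
Reagents that add atoms: none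
Why: Luche reduction gives clean 1,2-reduction of the enal to the allylic alcohol without touching the olefin geometry, the ester or, in the short cold reaction, the benzylic chloride.

Step 8
Reactants: 12 methyl 3-(chloromethyl)-5-[(E)-4-hydroxy-3-methylbut-2-enyl]-4-methoxybenzoate
Product: 13 methyl 3-[(E)-4-(tert-butyldimethylsilyloxy)-3-methylbut-2-enyl]-5-(chloromethyl)-4-methoxybenzoate
Conditions: TBSCl, imidazole, CH2Cl2, 0 °C
Reagents that add atoms: tert-butyldimethylsilyl chloride, CC(C)(C)[Si](C)(C)Cl
Why: Silylation of the unhindered primary allylic alcohol is fast at 0 °C, well ahead of any N-alkylation of imidazole by the benzylic chloride.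

Step 9
Reactants: 13 methyl 3-[(E)-4-(tert-butyldimethylsilyloxy)-3-methylbut-2-enyl]-5-(chloromethyl)-4-methoxybenzoate; 14 prop-1-ynylmagnesium bromide
Product: 16 methyl 3-(but-2-ynyl)-5-[(E)-4-(tert-butyldimethylsilyloxy)-3-methylbut-2-enyl]-4-methoxybenzoate, via prop-1-ynylzinc bromide 15 (not isolated)
Conditions: 14, ZnBr2, THF, 0 °C; then 13, PdCl2(DPEphos) (3 mol%), THF, rt
Reagents that add atoms: zinc bromide, Br[Zn]Br (zinc of intermediate 15; no atom of it remains in 16)
Why: Negishi coupling (benzylic C-Cl oxidative addition to zerovalent palladium, transmetalation from the alkynylzinc, reductive elimination); the alkynylzinc neither adds to the methyl ester nor is basic enough to turn the 1-aryl-2-butyne into an allene.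

Step 10
Reactants: 16 methyl 3-(but-2-ynyl)-5-[(E)-4-(tert-butyldimethylsilyloxy)-3-methylbut-2-enyl]-4-methoxybenzoate
Product: 18 methyl 3-[(E)-3-iodobut-2-enyl]-4-methoxy-5-[(E)-4-(tert-butyldimethylsilyloxy)-3-methylbut-2-enyl]benzoate, via alkenylzirconocene chloride 17 (not isolated)
Conditions: Cp2Zr(H)Cl (2 equiv), THF, rt to 40 °C; then I2, THF, -20 °C
Reagents that add atoms: chlorobis(cyclopentadienyl)zirconium hydride, [H][Zr](Cl)(C1C=CC=C1)C1C=CC=C1 (zirconocene of 17); iodine, II
Why: Hydrozirconation-iodination, in which H and Zr add syn across the alkyne, excess hydride lets zirconium settle on C3' beside the small methyl group (17), and iodinolysis with retention gives the E-iodide (H on C2' cis to I); the trisubstituted alkene and the silyl ether do not react, and the ester should be reduced only slowly.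

Step 11
Reactants: 19 4-methylpent-3-en-1-ol
Product: 20 4-methylpent-3-enal
Conditions: Dess-Martin periodinane, NaHCO3, CH2Cl2, 0 °C to rt; filtered, concentrated cold and used at once
Reagents that add atoms: none
Why: Dess-Martin oxidation under bicarbonate buffer is neutral, so the beta,gamma-unsaturated aldehyde should not slip into conjugation before it is used.

Step 12
Reactants: 18 methyl 3-[(E)-3-iodobut-2-enyl]-4-methoxy-5-[(E)-4-(tert-butyldimethylsilyloxy)-3-methylbut-2-enyl]benzoate; 20 4-methylpent-3-enal (2 equiv)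
Product: 22 methyl 3-[(2E,4R)-4-hydroxy-3,7-dimethylocta-2,6-dienyl]-4-methoxy-5-[(E)-4-(tert-butyldimethylsilyloxy)-3-methylbut-2-enyl]benzoate, via zirconocene chloride alkoxide 21 (not isolated)
Conditions: CrCl2 (15 mol%), (S)-N-[2-(4-isopropyl-4,5-dihydro-1,3-oxazol-2-yl)-6-methylphenyl]methanesulfonamide (17 mol%), 1,8-bis(dimethylamino)naphthalene (17 mol%), NiCl2·(2,9-dimethyl-1,10-phenanthroline) (2 mol%), Mn powder (2 equiv), Cp2ZrCl2 (1.2 equiv), LiCl (2 equiv), MeCN, rt; aqueous work-up
Reagents that add atoms: zirconocene dichloride, Cl[Zr](Cl)(C1C=CC=C1)C1C=CC=C1 (zirconium of intermediate 21; no atom of it remains in 22)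
Why: Zerovalent nickel, formed from the NiCl2 complex by Mn, inserts into the C3'-I bond of 18 with retention of the E geometry and passes the alkenyl group to trivalent chromium carrying the deprotonated oxazoline-sulfonamide; the alkenylchromium adds to the aldehyde carbon of 20 through a closed chromium-bound transition state to form the C3'-C4' bond, Cp2ZrCl2 takes the alkoxide off chromium as 21, and Mn returns chromium to the divalent state. The closest known reaction type is the catalytic asymmetric Nozaki-Hiyama-Kishi coupling of alkenyl iodides with aliphatic aldehydes. No ring is closed. The C4' stereocentre is set by the chiral ligand on chromium (reagent control), which tells the two faces of the aldehyde apart; neither partner has a stereocentre to interfere. The step needs enantioface selectivity, attack on the aldehyde and not the methyl ester, and intact olefins: the first rests on the ligand, the second on the low basicity and carbonyl selectivity of alkenylchromium species, and the third on the stereoretentive nickel-to-chromium transfer and the absence of any base able to conjugate 20 or the skipped aryl-alkenes.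

Step 13
Reactants: 22 methyl 3-[(2E,4R)-4-hydroxy-3,7-dimethylocta-2,6-dienyl]-4-methoxy-5-[(E)-4-(tert-butyldimethylsilyloxy)-3-methylbut-2-enyl]benzoate
Product: 23 methyl 3-[(2E,4R)-4-hydroxy-3,7-dimethylocta-2,6-dienyl]-5-[(E)-4-hydroxy-3-methylbut-2-enyl]-4-methoxybenzoate
Conditions: Bu4NF, THF, 0 °C to rt
Reagents that add atoms: none
Why: Fluoride-mediated desilylation, driven by the strong Si-F bond, frees the primary allylic alcohol without touching the ester, the alkenes or the C4' carbinol.

Step 14
Reactants: 23 methyl 3-[(2E,4R)-4-hydroxy-3,7-dimethylocta-2,6-dienyl]-5-[(E)-4-hydroxy-3-methylbut-2-enyl]-4-methoxybenzoate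
Product: 25 3-[(2E,4R)-4-hydroxy-3,7-dimethylocta-2,6-dienyl]-5-[(E)-4-hydroxy-3-methylbut-2-enyl]-4-methoxybenzoic acid, via lithium carboxylate 24 (not isolated)
Conditions: LiOH, THF/MeOH/H2O, rt; then 1 M HCl to pH 4, 0 °C
Reagents that add atoms: lithium hydroxide, [Li+].[OH-]
Why: Saponification (BAc2) of the unhindered methyl benzoate gives carboxylate 24, and cold acidification to pH 4 frees the acid without ionising the allylic C4' alcohol, so the stereocentre is untouched.

**Compound list**

1 | methyl 3-formyl-4-hydroxybenzoate | COC(=O)c1ccc(O)c(C=O)c1 | starting material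
2 | allyl bromide (3-bromoprop-1-ene) | C=CCBr | starting material
3 | methyl 3-formyl-4-(prop-2-enyloxy)benzoate | COC(=O)c1ccc(OCC=C)c(C=O)c1 | intermediate
4 | methyl 5-formyl-4-oxo-3-(prop-2-enyl)cyclohexa-1,5-diene-1-carboxylate (ortho-dienone, racemic, transient) | COC(=O)C1=CC(CC=C)C(=O)C(C=O)=C1 | intermediate
5 | methyl 3-formyl-4-hydroxy-5-(prop-2-enyl)benzoate | COC(=O)c1cc(CC=C)c(O)c(C=O)c1 | intermediate
6 | methyl 3-formyl-4-methoxy-5-(prop-2-enyl)benzoate | COC(=O)c1cc(CC=C)c(OC)c(C=O)c1 | intermediate
7 | methyl 3-(hydroxymethyl)-4-methoxy-5-(prop-2-enyl)benzoate | COC(=O)c1cc(CC=C)c(OC)c(CO)c1 | intermediate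
8 | methyl 4-methoxy-3-[(methylsulfonyloxy)methyl]-5-(prop-2-enyl)benzoate | COC(=O)c1cc(CC=C)c(OC)c(COS(C)(=O)=O)c1 | intermediate
9 | methyl 3-(chloromethyl)-4-methoxy-5-(prop-2-enyl)benzoate | COC(=O)c1cc(CC=C)c(OC)c(CCl)c1 | intermediate
10 | methacrolein (2-methylprop-2-enal) | CC(=C)C=O | starting material
11 | methyl 3-(chloromethyl)-4-methoxy-5-[(E)-3-methyl-4-oxobut-2-enyl]benzoate | COC(=O)c1cc(C/C=C(\C)C=O)c(OC)c(CCl)c1 | intermediate
12 | methyl 3-(chloromethyl)-5-[(E)-4-hydroxy-3-methylbut-2-enyl]-4-methoxybenzoate | COC(=O)c1cc(C/C=C(\C)CO)c(OC)c(CCl)c1 | intermediate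
13 | methyl 3-[(E)-4-(tert-butyldimethylsilyloxy)-3-methylbut-2-enyl]-5-(chloromethyl)-4-methoxybenzoate | COC(=O)c1cc(C/C=C(\C)CO[Si](C)(C)C(C)(C)C)c(OC)c(CCl)c1 | intermediate
14 | prop-1-ynylmagnesium bromide | CC#C[Mg]Br | starting material
15 | prop-1-ynylzinc bromide | CC#C[Zn]Br | intermediate
16 | methyl 3-(but-2-ynyl)-5-[(E)-4-(tert-butyldimethylsilyloxy)-3-methylbut-2-enyl]-4-methoxybenzoate | COC(=O)c1cc(CC#CC)c(OC)c(C/C=C(\C)CO[Si](C)(C)C(C)(C)C)c1 | intermediate
17 | chlorobis(cyclopentadienyl)zirconium (E)-but-2-en-2-yl complex of the arene (Zr on C3', trans to the benzylic CH2) | COC(=O)c1cc(C/C=C(\C)[Zr](Cl)(C2C=CC=C2)C2C=CC=C2)c(OC)c(C/C=C(\C)CO[Si](C)(C)C(C)(C)C)c1 | intermediate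
18 | methyl 3-[(E)-3-iodobut-2-enyl]-4-methoxy-5-[(E)-4-(tert-butyldimethylsilyloxy)-3-methylbut-2-enyl]benzoate | COC(=O)c1cc(C/C=C(\C)I)c(OC)c(C/C=C(\C)CO[Si](C)(C)C(C)(C)C)c1 | intermediate
19 | 4-methylpent-3-en-1-ol | CC(C)=CCCO | starting material
20 | 4-methylpent-3-enal | CC(C)=CCC=O | intermediate
21 | chlorobis(cyclopentadienyl)zirconium (4'R)-alkoxide of 22 | COC(=O)c1cc(C/C=C(\C)[C@H](O[Zr](Cl)(C2C=CC=C2)C2C=CC=C2)CC=C(C)C)c(OC)c(C/C=C(\C)CO[Si](C)(C)C(C)(C)C)c1 | intermediate
22 | methyl 3-[(2E,4R)-4-hydroxy-3,7-dimethylocta-2,6-dienyl]-4-methoxy-5-[(E)-4-(tert-butyldimethylsilyloxy)-3-methylbut-2-enyl]benzoate | COC(=O)c1cc(C/C=C(\C)[C@H](O)CC=C(C)C)c(OC)c(C/C=C(\C)CO[Si](C)(C)C(C)(C)C)c1 | intermediate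
23 | methyl 3-[(2E,4R)-4-hydroxy-3,7-dimethylocta-2,6-dienyl]-5-[(E)-4-hydroxy-3-methylbut-2-enyl]-4-methoxybenzoate | COC(=O)c1cc(C/C=C(\C)[C@H](O)CC=C(C)C)c(OC)c(C/C=C(\C)CO)c1 | intermediate
24 | lithium 3-[(2E,4R)-4-hydroxy-3,7-dimethylocta-2,6-dienyl]-5-[(E)-4-hydroxy-3-methylbut-2-enyl]-4-methoxybenzoate | [Li+].[O-]C(=O)c1cc(C/C=C(\C)[C@H](O)CC=C(C)C)c(OC)c(C/C=C(\C)CO)c1 | intermediate
25 | 3-[(2E,4R)-4-hydroxy-3,7-dimethylocta-2,6-dienyl]-5-[(E)-4-hydroxy-3-methylbut-2-enyl]-4-methoxybenzoic acid | COc1c(C/C=C(\C)CO)cc(C(=O)O)cc1C/C=C(\C)[C@H](O)CC=C(C)C | target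

**Step count**

Total: 14 steps. Longest linear sequence: 13 steps (from 1 through steps 1-10 and 12-14); step 11 is a one-step side branch.

**Steps most likely to fail**

Step 12. The ligand may discriminate the aldehyde faces poorly with this alpha-methyl-substituted alkenylchromium, and the aldehyde may conjugate or self-condense before it couples. The fallback sets out from 18 and 20 and comes back at 22, moving stereocontrol from the C-C bond formation to a ketone reduction.
- The coupling would be run without chiral ligand (excess CrCl2, NiCl2 1 mol%, DMSO/THF, rt) to give racemic methyl 3-[(2E)-4-hydroxy-3,7-dimethylocta-2,6-dienyl]-4-methoxy-5-[(E)-4-(tert-butyldimethylsilyloxy)-3-methylbut-2-enyl]benzoate F1.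
- Buffered Dess-Martin oxidation should give methyl 3-[(2E)-3,7-dimethyl-4-oxoocta-2,6-dienyl]-4-methoxy-5-[(E)-4-(tert-butyldimethylsilyloxy)-3-methylbut-2-enyl]benzoate F2.
- Corey-Bakshi-Shibata reduction with the (S)-2-methyl-oxazaborolidine and catecholborane in toluene at -78 °C should return 22 as the 4'R carbinol, the methyl-bearing alkenyl group acting as the large substituent.

Step 10. Zirconium may not settle cleanly on C3' (some C2' iodide would follow), and excess hydride may slowly reduce the methyl ester. The fallback sets out from 9 and comes back at 18; it fixes the position of the halogen by connectivity and swaps the roles of the two flanks, which the ring symmetry allows.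
- Commercial (E)-3-iodo-2-methylprop-2-en-1-ol would be silylated (TBSCl, imidazole) to (E)-tert-butyl[(3-iodo-2-methylprop-2-enyl)oxy]dimethylsilane F3.
- Zinc dust and LiCl in THF should convert 9 into [5-(methoxycarbonyl)-2-methoxy-3-(prop-2-enyl)benzyl]zinc chloride F4.
- Negishi coupling of F4 with F3 (Pd(PPh3)4, THF, rt to 50 °C) should give methyl 4-methoxy-3-(prop-2-enyl)-5-[(E)-4-(tert-butyldimethylsilyloxy)-3-methylbut-2-enyl]benzoate F5, with the olefin geometry carried over from the iodide.
- Cross-metathesis of the allyl group of F5 with isopropenylboronic acid pinacol ester (second-generation Hoveyda-Grubbs catalyst, CH2Cl2, 40 °C) should favour methyl 4-methoxy-3-[(Z)-3-(4,4,5,5-tetramethyl-1,3,2-dioxaborolan-2-yl)but-2-enyl]-5-[(E)-4-(tert-butyldimethylsilyloxy)-3-methylbut-2-enyl]benzoate F6, with the bulky boronate trans to the benzylic carbon; any minor isomer would be removed at this stage.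
- Treatment with NaOH and then I2 (THF, 0 °C) replaces boron by iodine with retention and should give 18.

Step 6. The allyl double bond may migrate into conjugation with the ring, the allyl arene may homodimerise, and turnover with the electron-poor 1,1-disubstituted partner may be sluggish. The fallback sets out from 9 and comes back at 11, replacing metathesis by carbonyl olefination.
- Lemieux-Johnson cleavage of the allyl group (OsO4 cat., NaIO4, 2,6-lutidine, dioxane/H2O, rt) should give methyl 3-(chloromethyl)-4-methoxy-5-(2-oxoethyl)benzoate F7.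
- Wittig reaction of F7 with commercial 2-(triphenylphosphoranylidene)propanal (toluene, rt) should give the E-enal 11, E-selectivity being normal for this stabilised ylide.

**Further compounds**

F1 | step 12 | racemic methyl 3-[(2E)-4-hydroxy-3,7-dimethylocta-2,6-dienyl]-4-methoxy-5-[(E)-4-(tert-butyldimethylsilyloxy)-3-methylbut-2-enyl]benzoate | COC(=O)c1cc(C/C=C(\C)C(O)CC=C(C)C)c(OC)c(C/C=C(\C)CO[Si](C)(C)C(C)(C)C)c1
F2 | step 12 | methyl 3-[(2E)-3,7-dimethyl-4-oxoocta-2,6-dienyl]-4-methoxy-5-[(E)-4-(tert-butyldimethylsilyloxy)-3-methylbut-2-enyl]benzoate | COC(=O)c1cc(C/C=C(\C)C(=O)CC=C(C)C)c(OC)c(C/C=C(\C)CO[Si](C)(C)C(C)(C)C)c1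
F3 | step 10 | (E)-tert-butyl[(3-iodo-2-methylprop-2-enyl)oxy]dimethylsilane | I/C=C(\C)CO[Si](C)(C)C(C)(C)C
F4 | step 10 | [5-(methoxycarbonyl)-2-methoxy-3-(prop-2-enyl)benzyl]zinc chloride | COC(=O)c1cc(CC=C)c(OC)c(C[Zn]Cl)c1
F5 | step 10 | methyl 4-methoxy-3-(prop-2-enyl)-5-[(E)-4-(tert-butyldimethylsilyloxy)-3-methylbut-2-enyl]benzoate | COC(=O)c1cc(CC=C)c(OC)c(C/C=C(\C)CO[Si](C)(C)C(C)(C)C)c1
F6 | step 10 | methyl 4-methoxy-3-[(Z)-3-(4,4,5,5-tetramethyl-1,3,2-dioxaborolan-2-yl)but-2-enyl]-5-[(E)-4-(tert-butyldimethylsilyloxy)-3-methylbut-2-enyl]benzoate | COC(=O)c1cc(C/C=C(\C)B2OC(C)(C)C(C)(C)O2)c(OC)c(C/C=C(\C)CO[Si](C)(C)C(C)(C)C)c1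
F7 | step 6 | methyl 3-(chloromethyl)-4-methoxy-5-(2-oxoethyl)benzoate | COC(=O)c1cc(CC=O)c(OC)c(CCl)c1
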